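## The problem

The target 24 is an ether of two coumarins: C6 of unit A (a 7-hydroxycoumarin) is bonded through oxygen to C5 of unit B (a 6,7-dihydroxycoumarin). It has no stereocentre, so the task is purely regiochemical: five oxygens on two benzenoid rings, two lactones and one ether must each reach the right carbon. The ether is the difficult bond. On unit B its oxygen stands between C4a and the oxygen-bearing C6, and on unit A next to the C7 oxygen, so a direct aryl–oxygen coupling would have to join two electron-rich, ortho-crowded partners. The benzenoid ring of unit B is 1,2,3,5-tetraoxygenated with C4a between two oxygens, and these two (the C5 ether oxygen and the C8a lactone oxygen) must be told apart. The free catechol of unit B is easily oxidized and both lactones open under hydride, hydroxide or enolate conditions, so the phenols must stay as methyl ethers and the pyranone rings must come late. The enabling feature is the benzenoid ring of unit A: carbon at C4a, oxygen at C8a and C7 in a 1,3-relationship, hydrogen at C8 and C5. This is the 2,4-dihydroxybenzoate pattern that a 3,5-dioxoheptanoate ending in an aldehyde gives on aldol folding. In that chain the ether oxygen sits on C6, a saturated carbon, so the ether can be made by phenol alkylation and becomes a diaryl ether when ring A is built around it.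

## Retrosynthesis

**24 to 23.** The three O–CH3 bonds are cut last. Carrying the catechol and the C7 phenol of unit A as methyl ethers keeps every earlier intermediate stable to air and base. The forward step only asks that BBr3 spare two coumarin lactones and a diaryl ether, which it normally does.

**23 to 20 and 21.** In each unit the C3=C4 double bond and the O1–C2 lactone bond are cut, giving the bis-salicylaldehyde 20 and two equivalents of the ylide 21. A Pechmann-type closure would need regiocontrol on two different electron-rich rings. A Knoevenagel route would leave 3-carboxyl groups to remove. The Wittig lactonization closes both pyranone rings in one operation with the same reagent. It must cope with the doubly ortho-substituted aldehyde of unit B.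

**20 to 16 via 19, 18 and 17.** No skeletal bond is cut here; the oxidation level and the protection are adjusted. The two ortho-phenols of 20 come from BCl3 cleavage of the methoxy group next to each formyl group of 19. The formyl groups come from the diol 18 and this from the diester 17. 17 is the dimethyl ether of the resorcylate 16. The methylation is needed because a free 2,4-dihydroxybenzyl alcohol would not survive. The ester level is kept this far because esters are what the ring-forming chemistry delivers and what the enolate steps tolerate on ring B.

**16 to 13 (key disconnection).** The C4a–C5 bond of ring A is cut by a retro-aldol, and the two phenols are read as ketones. Ring A unfolds to the open chain 13, a 7,7-dimethoxy-3,5-dioxoheptanoate carrying the ring-B aryloxy group on C6. Cutting the ether C–O bond instead would lead back to a hindered Ullmann coupling. Cutting two ring bonds (a cycloaddition) would make regiochemistry depend on orbital control. The chosen cut fixes every substituent of ring A by its place in a linear chain. The precursor has one ring fewer and no diaryl ether. The forward reaction must favour carbon cyclization at C2 over oxygen cyclization.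

**13 to 10 and 11.** The C4–C5 bond of the chain is cut (Claisen). The ester 10 acylates the dianion 12 of methyl acetoacetate 11. The three-carbon ester 10 already holds the aryloxy carbon and the masked aldehyde. The ring-B benzoate must stay a spectator, which its two ortho substituents and three donor groups should ensure.

**10 to 5, 6 and 8.** The acetal carbon is cut from the aryloxyacetate (C–C, Claisen formylation of 7 with methyl formate 8, then acetalization of 9). The O–CH2 bond is then cut (alkylation of phenol 5 with methyl bromoacetate 6). This O–CH2 bond is the future diaryl ether bond, made here as a simple SN2 reaction at a primary carbon. The weak point is that the enolate of 7 has an ortho ester within reach; the formate must win.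

**5 to 1 and 2.** The aryl–carbonyl bond is cut back to 1,2,3,5-tetramethoxybenzene 1 and methyl chloroformate 2. The two ring C–H positions of 1 are equivalent, so lithiation and carboxylation give 4 without a regiochemical question. The only selective event is the loss of one methyl group from 4. The C2 methoxy, squeezed between the ester and the C3 methoxy, is expected to leave.

## Roads not taken

**Alternative 1:** The cut is at the O1–C8a bond of both units, leading to the trimethyl ether A1 (identical with 23) from the bis-(E)-cinnamic acid A2. Forward, riboflavin under visible light and O2 would isomerize both acrylic acid arms to Z and then oxidatively bond each carboxylate oxygen to the ortho ring carbon.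

- Merits: no ortho oxygen has to be installed beforehand. A2 could come in a few steps from a doubly formylated diaryl ether. The route would be clearly shorter than the one chosen.
- Weak points: ring A of A2 has two ortho C–H positions, and only the one para to the aryloxy group gives the target. Two independent photo-oxidative events must both succeed on one electron-rich molecule under O2. The diaryl ether must be made by aryl–oxygen bond formation next to two ortho substituents.
- Comparison: the chosen plan is longer. Against that it sets lactone oxygens that are in place before the rings close, and reaction types with direct analogy at every step.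

**Alternative 2:** The cut removes four bonds of the pyranone ring of unit B (C8a–O1, C4a–C4, C3–C4, O1–C2). The silylaryl triflate A4 would give an aryne with CsF. DMF would add across it, and dimethyl malonate would condense with the resulting ortho-quinone methide to give the coumarin-3-carboxylate A3.

- Merits: four bonds form in one step. The aryloxy group next to the aryne should direct the DMF oxygen to C8a, so regiochemistry is favourable.
- Weak points: A4 is a pentasubstituted benzene that needs its own multistep synthesis, including an aryl–oxygen coupling. The coumarin of unit A, a Michael acceptor, must survive fluoride and malonate anion. The 3-ester of A3 must be hydrolysed and decarboxylated at high temperature.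
- Comparison: this alternative is more convergent for unit B. The chosen plan avoids the aryl–oxygen coupling and the decarboxylation, and closes both pyranone rings with one reagent.

**Alternative 3:** The cut is at C5–C6 and C7–C8 of ring A. The pyranone A6 and the silyl ketene acetal A7 (from the aryloxyacetate 7) would combine in an inverse-demand Diels–Alder reaction, then lose CO2 and methanol to give the salicylate A5.

- Merits: this builds ring A from 7 in one step where the chosen plan needs four. It uses the same saturated-carbon trick for the ether, and it delivers the two ring-A oxygens already differentiated. In step economy for this part it is better.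
- Weak points: A6 needs a separate synthesis, and its 4-methoxy donor lowers its reactivity as an electron-poor diene. Making A7 from 7 with strong base meets the same ortho-ester hazard as the formylation. The orientation of the addition, and whether methanol or silanol is lost, rest on orbital and leaving-group preferences.
- Comparison: the chosen plan uses commodity reagents, and a linear chain whose connectivity alone dictates the substitution pattern.

Key step: step 7

Assumption: compounds 9, 10, 13 and 14 have one stereocentre (the chain carbon bearing the aryloxy group) and are handled as racemates, because this carbon becomes sp2 in step 7; 9 and 14 exist largely as enols.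

## Route

Step 1
Reactants: 1 1,2,3,5-tetramethoxybenzene; 2 methyl chloroformate
Product: 4 methyl 2,3,4,6-tetramethoxybenzoate, via aryllithium 3 (not isolated)
Conditions: n-BuLi, TMEDA, THF, 0 °C; then added to ClCO2Me, THF, −78 °C
Reagents that add atoms: none
Why: Directed ortho-metalation; the only ring C–H type of 1 lies between two methoxy groups, and the aryllithium 3 is acylated by the chloroformate. Inverse addition and the two ortho-methoxy groups of 4 should suppress a second addition.

Step 2
Reactants: 4 methyl 2,3,4,6-tetramethoxybenzoate
Product: 5 methyl 2-hydroxy-3,4,6-trimethoxybenzoate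
Conditions: BCl3 (1.2 equiv), CH2Cl2, −78 to 0 °C; H2O
Reagents that add atoms: none
Why: Chelation-controlled ether cleavage by BCl3 bound to the ester carbonyl. Of the two ortho-methoxy groups, the one at C2 is buttressed by the C3 methoxy, twisted out of plane and more Lewis basic, as in the usual loss of the 2-methyl group from 2,3,4-trimethoxyaryl carbonyl compounds, so 5 should predominate.

Step 3
Reactants: 5 methyl 2-hydroxy-3,4,6-trimethoxybenzoate; 6 methyl bromoacetate
Product: 7 methyl 3,4,6-trimethoxy-2-(2-methoxy-2-oxoethoxy)benzoate
Conditions: K2CO3, DMF, 60 °C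
Reagents that add atoms: none
Why: Williamson ether synthesis (SN2) of the phenoxide at a primary α-bromo ester. K2CO3 is too weak to enolize the product ester, so no Dieckmann closure is expected here.

Step 4
Reactants: 7 methyl 3,4,6-trimethoxy-2-(2-methoxy-2-oxoethoxy)benzoate; 8 methyl formate
Product: 9 methyl 3-oxo-2-[3,4,6-trimethoxy-2-(methoxycarbonyl)phenoxy]propanoate (racemic; mainly the 3-hydroxyacrylate enol)
Conditions: NaH, HCO2Me (large excess), THF, 0 °C to rt; cold 1 M HCl work-up
Reagents that add atoms: none
Why: Crossed Claisen condensation (α-formylation of an aryloxyacetate), driven by the stabilized enolate of 9. The large excess of unhindered formate should outrun Dieckmann attack on the di-ortho-substituted, electron-rich benzoate.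

Step 5
Reactants: 9 methyl 3-oxo-2-[3,4,6-trimethoxy-2-(methoxycarbonyl)phenoxy]propanoate
Product: 10 methyl 3,3-dimethoxy-2-[3,4,6-trimethoxy-2-(methoxycarbonyl)phenoxy]propanoate (racemic)
Conditions: HC(OMe)3, MeOH, TsOH (cat.), rt; NaOMe quench before concentration
Reagents that add atoms: trimethyl orthoformate, COC(OC)OC; methanol (solvent, exchanges with it), CO
Why: Acid-catalysed acetalization of the formyl group, with the orthoformate removing water. The basic quench keeps the acetal from eliminating methanol to the enol ether.

Step 6
Reactants: 10 methyl 3,3-dimethoxy-2-[3,4,6-trimethoxy-2-(methoxycarbonyl)phenoxy]propanoate; 11 methyl acetoacetate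
Product: 13 methyl 7,7-dimethoxy-3,5-dioxo-6-[3,4,6-trimethoxy-2-(methoxycarbonyl)phenoxy]heptanoate (racemic), via acetoacetate dianion 12 (not isolated)
Conditions: 11, NaH, THF, 0 °C, then n-BuLi, 0 °C; 10 added at −78 °C, to −20 °C; AcOH
Reagents that add atoms: none
Why: Claisen-type acylation of the γ-carbon of the acetoacetate dianion by the activated α-aryloxy ester. The hindered ring-B benzoate should not compete, and the product is protected as its dianion until the quench.

Step 7
Reactants: 13 methyl 7,7-dimethoxy-3,5-dioxo-6-[3,4,6-trimethoxy-2-(methoxycarbonyl)phenoxy]heptanoate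
Product: 16 methyl 2-[2,4-dihydroxy-5-(methoxycarbonyl)phenoxy]-3,4,6-trimethoxybenzoate, via 3,5,7-trioxo aldehyde 14 (not isolated), via 4-pyranone 15 (not isolated)
Conditions: 1 M HCl, THF–H2O, 40 °C; then K2CO3/KHCO3 buffer (pH 10), MeOH–H2O, rt; AcOH to pH 4
Reagents that add atoms: none
Why: Aqueous acid hydrolyses the acetal to the trioxo aldehyde 14, which is present as its hydroxymethylene enol and partly closed through the C3 enol oxygen to the 4-pyranone 15. At pH 10 hydroxide should add to the unsubstituted ring carbon of 15 next to oxygen and reopen it to the enolate of 14, so both forms feed the same open chain. The C2 enolate (between ester and C3 ketone) then attacks the aldehyde carbon C7 in a 6-(enolendo)-exo-trig aldol closure that forms the C4a–C5 bond of ring A; loss of water and enolization of the C3 and C5 carbonyls give the benzenoid ring. The closest known reaction type is the biomimetic aldol cyclization of 3,5,7-tricarbonyl esters, and of the (4-oxopyran-2-yl)acetates that mask them, to 2,4-dihydroxybenzoates. No stereocentre is formed and the one at C6 is lost on aromatization. The step needs carbon cyclization at C2 to win over oxygen cyclization and Claisen closure. Only the C2-to-C7 closure gives a six-membered carbocycle that can aromatize: Claisen attack of C6 on the ester would leave a quaternary carbon and stay reversible, and pyranone formation is reversible in base. The hindered ring-B benzoate should not accept the C6 enolate at this pH.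

Step 8
Reactants: 16 methyl 2-[2,4-dihydroxy-5-(methoxycarbonyl)phenoxy]-3,4,6-trimethoxybenzoate
Product: 17 methyl 2-[2,4-dimethoxy-5-(methoxycarbonyl)phenoxy]-3,4,6-trimethoxybenzoate
Conditions: MeI, K2CO3, DMF, 50 °C
Reagents that add atoms: iodomethane, CI
Why: Williamson O-methylation of both phenols, the chelated one ortho to the ester needing gentle warming. Protection is required because a free 2,4-dihydroxybenzyl alcohol from step 9 would ionize to quinone methides.

Step 9
Reactants: 17 methyl 2-[2,4-dimethoxy-5-(methoxycarbonyl)phenoxy]-3,4,6-trimethoxybenzoate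
Product: 18 [2-[5-(hydroxymethyl)-2,4-dimethoxyphenoxy]-3,4,6-trimethoxyphenyl]methanol
Conditions: LiAlH4, THF, 0 °C to reflux; H2O, aq. NaOH work-up
Reagents that add atoms: none
Why: Hydride reduction of both methyl esters to benzylic alcohols. LiAlH4 at reflux reduces even the di-ortho-substituted ring-B ester, and the aryl ethers are inert.

Step 10
Reactants: 18 [2-[5-(hydroxymethyl)-2,4-dimethoxyphenoxy]-3,4,6-trimethoxyphenyl]methanol
Product: 19 2-(5-formyl-2,4-dimethoxyphenoxy)-3,4,6-trimethoxybenzaldehyde
Conditions: activated MnO2 (excess), CH2Cl2, rt to reflux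
Reagents that add atoms: none
Why: MnO2 oxidation is selective for benzylic alcohols and stops at the aldehyde. Its neutral conditions suit these acid-sensitive, electron-rich benzylic alcohols.

Step 11
Reactants: 19 2-(5-formyl-2,4-dimethoxyphenoxy)-3,4,6-trimethoxybenzaldehyde
Product: 20 2-(5-formyl-4-hydroxy-2-methoxyphenoxy)-6-hydroxy-3,4-dimethoxybenzaldehyde
Conditions: BCl3 (3 equiv), CH2Cl2, −78 to 0 °C; H2O
Reagents that add atoms: none
Why: Chelation-controlled cleavage by BCl3 of the one methoxy group ortho to each formyl group. The diaryl ether cannot be cleaved, and any further loss of a methyl group is harmless because all are removed in step 13.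

Step 12
Reactants: 20 2-(5-formyl-4-hydroxy-2-methoxyphenoxy)-6-hydroxy-3,4-dimethoxybenzaldehyde; 21 ethyl (triphenylphosphoranylidene)acetate
Product: 23 6-[(6,7-dimethoxy-2-oxo-2H-chromen-5-yl)oxy]-7-methoxy-2H-chromen-2-one, via bis(2-hydroxycinnamate) diester 22 (not isolated)
Conditions: Ph3P=CHCO2Et (2.5 equiv), N,N-diethylaniline, 210 °C
Reagents that add atoms: none
Why: Wittig olefination of both aldehydes with the stabilized ylide, followed by thermal E-to-Z isomerization and lactonization of the 2-hydroxycinnamates 22. This is the standard salicylaldehyde-to-coumarin annulation.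

Step 13
Reactants: 23 6-[(6,7-dimethoxy-2-oxo-2H-chromen-5-yl)oxy]-7-methoxy-2H-chromen-2-one
Product: 24 6-[(6,7-dihydroxy-2-oxo-2H-chromen-5-yl)oxy]-7-hydroxy-2H-chromen-2-one
Conditions: BBr3 (excess), CH2Cl2, −78 °C to rt; H2O
Reagents that add atoms: none
Why: Lewis-acid cleavage of the three aryl methyl ethers by BBr3. Coumarin lactones and diaryl ethers survive and are recovered on aqueous work-up.

## Compound list

1 | 1,2,3,5-tetramethoxybenzene | COc1cc(OC)c(OC)c(OC)c1 | starting material
2 | methyl chloroformate | COC(=O)Cl | starting material
3 | (2,3,4,6-tetramethoxyphenyl)lithium | [Li]c1c(OC)cc(OC)c(OC)c1OC | intermediate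
4 | methyl 2,3,4,6-tetramethoxybenzoate | COC(=O)c1c(OC)cc(OC)c(OC)c1OC | intermediate
5 | methyl 2-hydroxy-3,4,6-trimethoxybenzoate | COC(=O)c1c(OC)cc(OC)c(OC)c1O | intermediate
6 | methyl bromoacetate | COC(=O)CBr | starting material
7 | methyl 3,4,6-trimethoxy-2-(2-methoxy-2-oxoethoxy)benzoate | COC(=O)COc1c(OC)c(OC)cc(OC)c1C(=O)OC | intermediate
8 | methyl formate | COC=O | starting material
9 | methyl 3-oxo-2-[3,4,6-trimethoxy-2-(methoxycarbonyl)phenoxy]propanoate (racemic; mainly enol) | COC(=O)C(C=O)Oc1c(OC)c(OC)cc(OC)c1C(=O)OC | intermediate
10 | methyl 3,3-dimethoxy-2-[3,4,6-trimethoxy-2-(methoxycarbonyl)phenoxy]propanoate (racemic) | COC(=O)C(Oc1c(OC)c(OC)cc(OC)c1C(=O)OC)C(OC)OC | intermediate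
11 | methyl acetoacetate | CC(=O)CC(=O)OC | starting material
12 | methyl acetoacetate dianion (sodium lithium salt) | [Na+].[Li+].[CH2-]C(=O)[CH-]C(=O)OC | intermediate
13 | methyl 7,7-dimethoxy-3,5-dioxo-6-[3,4,6-trimethoxy-2-(methoxycarbonyl)phenoxy]heptanoate (racemic) | COC(=O)CC(=O)CC(=O)C(Oc1c(OC)c(OC)cc(OC)c1C(=O)OC)C(OC)OC | intermediate
14 | methyl 3,5,7-trioxo-6-[3,4,6-trimethoxy-2-(methoxycarbonyl)phenoxy]heptanoate (racemic; enolized) | COC(=O)CC(=O)CC(=O)C(C=O)Oc1c(OC)c(OC)cc(OC)c1C(=O)OC | intermediate
15 | methyl 3,4,6-trimethoxy-2-{[6-(2-methoxy-2-oxoethyl)-4-oxo-4H-pyran-3-yl]oxy}benzoate | COC(=O)Cc1cc(=O)c(Oc2c(OC)c(OC)cc(OC)c2C(=O)OC)co1 | intermediate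
16 | methyl 2-[2,4-dihydroxy-5-(methoxycarbonyl)phenoxy]-3,4,6-trimethoxybenzoate | COC(=O)c1cc(Oc2c(OC)c(OC)cc(OC)c2C(=O)OC)c(O)cc1O | intermediate
17 | methyl 2-[2,4-dimethoxy-5-(methoxycarbonyl)phenoxy]-3,4,6-trimethoxybenzoate | COC(=O)c1cc(Oc2c(OC)c(OC)cc(OC)c2C(=O)OC)c(OC)cc1OC | intermediate
18 | [2-[5-(hydroxymethyl)-2,4-dimethoxyphenoxy]-3,4,6-trimethoxyphenyl]methanol | OCc1cc(Oc2c(OC)c(OC)cc(OC)c2CO)c(OC)cc1OC | intermediate
19 | 2-(5-formyl-2,4-dimethoxyphenoxy)-3,4,6-trimethoxybenzaldehyde | O=Cc1cc(Oc2c(OC)c(OC)cc(OC)c2C=O)c(OC)cc1OC | intermediate
20 | 2-(5-formyl-4-hydroxy-2-methoxyphenoxy)-6-hydroxy-3,4-dimethoxybenzaldehyde | O=Cc1cc(Oc2c(OC)c(OC)cc(O)c2C=O)c(OC)cc1O | intermediate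
21 | ethyl (triphenylphosphoranylidene)acetate | CCOC(=O)C=P(c1ccccc1)(c1ccccc1)c1ccccc1 | starting material
22 | ethyl 3-[5-[2-(3-ethoxy-3-oxoprop-1-enyl)-3-hydroxy-5,6-dimethoxyphenoxy]-2-hydroxy-4-methoxyphenyl]prop-2-enoate (E/Z mixture) | CCOC(=O)C=Cc1cc(Oc2c(OC)c(OC)cc(O)c2C=CC(=O)OCC)c(OC)cc1O | intermediate
23 | 6-[(6,7-dimethoxy-2-oxo-2H-chromen-5-yl)oxy]-7-methoxy-2H-chromen-2-one | COc1cc2oc(=O)ccc2cc1Oc1c(OC)c(OC)cc2oc(=O)ccc12 | intermediate
24 | 6-[(6,7-dihydroxy-2-oxo-2H-chromen-5-yl)oxy]-7-hydroxy-2H-chromen-2-one | O=c1ccc2cc(Oc3c(O)c(O)cc4oc(=O)ccc34)c(O)cc2o1 | target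

## Step count and least certain steps

Total: 13 steps. Longest linear sequence: 13 steps, from 1 to 24; the route is fully linear.

**Step 7 (key step).** Oxygen cyclization may outrun carbon cyclization: the 4-pyranone may not reopen at this pH, the 3,5-dioxo ester may lactonize to a 4-hydroxy-2-pyranone, or the β-keto aldehyde may be deformylated by retro-Claisen cleavage. Fallback: give up the folding and make the ether by copper-catalysed Ullmann coupling. Methyl 5-bromo-2,4-dimethoxybenzoate F1 is obtained by NBS bromination of methyl 2,4-dimethoxybenzoate. It is coupled with phenol 5 (copper iodide CuI, picolinic acid, K3PO4, DMSO, 90 °C) to give 17 directly. The fallback sets out from 5 and rejoins the route at 17.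

**Step 4.** Dieckmann closure of the ester enolate of 7 onto the neighbouring benzoate (5-exo-trig, to a 3-hydroxybenzofuran-2-carboxylate) may compete with intermolecular formylation. Fallback: avoid the ester enolate altogether. Methyl 2-bromo-3,3-dimethoxypropanoate F2 is made from methyl (E)-3-methoxyacrylate with NBS in methanol. Phenol 5 is alkylated with it (K2CO3, DMF, 50 °C) to give 10. The fallback sets out from 5 and rejoins at 10.

**Step 6.** Proton transfer from the α-carbon of 10 to the dianion, followed by β-elimination of methoxide, may take the place of acylation. Fallback: an aldol in place of the Claisen step. Ester 10 is reduced with i-Bu2AlH (CH2Cl2, −78 °C) to methyl 2-[(1,1-dimethoxy-3-oxopropan-2-yl)oxy]-3,4,6-trimethoxybenzoate F3. This aldehyde adds the dianion 12 at −78 °C to give methyl 5-hydroxy-7,7-dimethoxy-3-oxo-6-[3,4,6-trimethoxy-2-(methoxycarbonyl)phenoxy]heptanoate F4. Oxidation with Dess–Martin periodinane gives 13. The fallback sets out from 10 and rejoins at 13.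

**Step 2.** Cleavage may occur at the other ortho-methoxy group (C6) or at both. Fallback: replace selective demethylation by selective methylation. With excess BCl3 at rt, 4 loses both ortho-methyl groups to give methyl 2,6-dihydroxy-3,4-dimethoxybenzoate F5. One equivalent of MeI (K2CO3, acetone) should methylate the less hindered hydroxyl at C6, leaving the chelated C2 hydroxyl, to give 5. The fallback sets out from 4 and rejoins at 5.

**Step 12.** Olefination of the doubly ortho-substituted ring-B aldehyde may be incomplete, or an E-cinnamate may fail to isomerize and lactonize. Fallback: Knoevenagel condensation of 20 with Meldrum's acid (piperidinium acetate, EtOH) to 5-[(3-carboxy-7-methoxy-2-oxo-2H-chromen-6-yl)oxy]-6,7-dimethoxy-2-oxo-2H-chromene-3-carboxylic acid F6. Double decarboxylation (copper powder, quinoline, 200 °C) then gives 23. The fallback sets out from 20 and rejoins at 23.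

## Further compounds

F1 | step 7 | methyl 5-bromo-2,4-dimethoxybenzoate | COC(=O)c1cc(Br)c(OC)cc1OC
F2 | step 4 | methyl 2-bromo-3,3-dimethoxypropanoate (racemic) | COC(=O)C(Br)C(OC)OC
F3 | step 6 | methyl 2-[(1,1-dimethoxy-3-oxopropan-2-yl)oxy]-3,4,6-trimethoxybenzoate (racemic) | O=CC(Oc1c(OC)c(OC)cc(OC)c1C(=O)OC)C(OC)OC
F4 | step 6 | methyl 5-hydroxy-7,7-dimethoxy-3-oxo-6-[3,4,6-trimethoxy-2-(methoxycarbonyl)phenoxy]heptanoate (racemic, diastereomer mixture) | COC(=O)CC(=O)CC(O)C(Oc1c(OC)c(OC)cc(OC)c1C(=O)OC)C(OC)OC
F5 | step 2 | methyl 2,6-dihydroxy-3,4-dimethoxybenzoate | COC(=O)c1c(O)cc(OC)c(OC)c1O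
F6 | step 12 | 5-[(3-carboxy-7-methoxy-2-oxo-2H-chromen-6-yl)oxy]-6,7-dimethoxy-2-oxo-2H-chromene-3-carboxylic acid | COc1cc2oc(=O)c(C(=O)O)cc2cc1Oc1c(OC)c(OC)cc2oc(=O)c(C(=O)O)cc12
A1 | alternative 1 | 6-[(6,7-dimethoxy-2-oxo-2H-chromen-5-yl)oxy]-7-methoxy-2H-chromen-2-one | COc1cc2oc(=O)ccc2cc1Oc1c(OC)c(OC)cc2oc(=O)ccc12
A2 | alternative 1 | (E)-3-[3-[6-[(E)-2-carboxyethenyl]-2,3-dimethoxyphenoxy]-4-methoxyphenyl]prop-2-enoic acid | COc1ccc(/C=C/C(=O)O)cc1Oc1c(OC)c(OC)ccc1/C=C/C(=O)O
A3 | alternative 2 | methyl 6,7-dimethoxy-5-[(7-methoxy-2-oxo-2H-chromen-6-yl)oxy]-2-oxo-2H-chromene-3-carboxylate | COC(=O)c1cc2c(Oc3cc4ccc(=O)oc4cc3OC)c(OC)c(OC)cc2oc1=O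
A4 | alternative 2 | 4,5-dimethoxy-3-[(7-methoxy-2-oxo-2H-chromen-6-yl)oxy]-2-(trimethylsilyl)phenyl trifluoromethanesulfonate | COc1cc(OS(=O)(=O)C(F)(F)F)c([Si](C)(C)C)c(Oc2cc3ccc(=O)oc3cc2OC)c1OC
A5 | alternative 3 | methyl 2-[2-hydroxy-4-methoxy-5-(methoxycarbonyl)phenoxy]-3,4,6-trimethoxybenzoate | COC(=O)c1cc(Oc2c(OC)c(OC)cc(OC)c2C(=O)OC)c(O)cc1OC
A6 | alternative 3 | methyl 4-methoxy-2-oxo-2H-pyran-5-carboxylate | COC(=O)c1coc(=O)cc1OC
A7 | alternative 3 | methyl 3,4,6-trimethoxy-2-{[2-methoxy-2-(trimethylsilyloxy)ethenyl]oxy}benzoate (E/Z mixture) | COC(O[Si](C)(C)C)=COc1c(OC)c(OC)cc(OC)c1C(=O)OC
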